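**Assumption:** iridoid numbering is used for locants (C1 = acetal carbon, C3=C4 enol ether, C5/C9 ring fusion, C10 = CH2Cl, C11 = CH2O on C4); β = the face of H‑9. The target is then 1β‑O‑iVal, 5β‑OH, 7β‑OAc, 8α‑OH/8β‑CH2Cl, 9β‑H, with an (R) side‑chain centre.

## Retrosynthetic overview

1. Last bond: the C11–O ester, joining core allylic alcohol **15** with (R)‑2‑(isovaleryloxy)isovaleric acid **20** (made from D‑valine).
2. **15** comes from 4‑formyl enol ether **14** (NaBH4), and **14** from lactol **13** (C1 acylation). The dihydropyran ring is formed last, by acid cyclisation of cyclopentane **12**, which carries a masked C1 aldehyde and a masked 2‑substituted malondialdehyde (C3/C11).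
3. 7‑OAc/8‑OH/10‑Cl come from allylic alcohol **8** by β‑epoxidation, Payne rearrangement–hydrolysis (inverts C8), primary chlorination and acetylation. C11 comes from a Wittig reaction; 5‑OH from enolate hydroxylation anti to the C9 substituent.
4. The cyclopentene ring is formed first, by a phosphine‑catalysed asymmetric [3+2] annulation of allenoate **4** with bis‑acetal enone **3** (from **1** + **2**).

## Core fragment

**Step 1**
Reactants: **1** 1,1‑dimethoxypropan‑2‑one; **2** 2,2‑dimethoxyacetaldehyde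
Product: **3** (E)‑1,1,5,5‑tetramethoxypent‑3‑en‑2‑one
Conditions: NaOH (0.2 equiv), MeOH/H2O, 0 °C → rt
Reagents that add atoms: none
Why: Crossed aldol (Claisen–Schmidt) condensation; only the CH3 of **1** is enolisable and **2** cannot self‑condense, so a single (E)‑enone forms.

**Step 2**
Reactants: **3**; **4** ethyl buta‑2,3‑dienoate
Product: **5** ethyl (4R,5S)‑4‑(2,2‑dimethoxyacetyl)‑5‑(dimethoxymethyl)cyclopent‑1‑ene‑1‑carboxylate (trans)
Conditions: binaphthyl tert‑butyl‑phosphepine (10 mol %), toluene, rt (use the catalyst enantiomer that gives the (4R,5S) product)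
Reagents that add atoms: none
Why: Lu phosphine‑catalysed [3+2] annulation; the ester‑bearing allenoate carbon bonds to the enone β‑carbon (C9), the E‑alkene gives the trans product, and the chiral phosphine sets C9 (C5 is re‑set in step 3).

**Step 3**
Reactants: **5**
Product: **6** ethyl (4R,5R)‑4‑(2,2‑dimethoxyacetyl)‑5‑(dimethoxymethyl)‑4‑(triethylsilyloxy)cyclopent‑1‑ene‑1‑carboxylate (5β‑OTES, trans to the C9 CH(OMe)2 group)
Conditions: KHMDS, THF, −78 °C; 2‑(phenylsulfonyl)‑3‑phenyloxaziridine; then TESCl, −78 → 0 °C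
Reagents that add atoms: Davis oxaziridine O=S(=O)(N1OC1c1ccccc1)c1ccccc1; TESCl CC[Si](Cl)(CC)CC
Why: Davis enolate hydroxylation; the ketone can enolise only towards C5 (the other α‑carbon is an acetal CH), and the oxidant approaches anti to the adjacent C9 substituent, giving 5β‑O with the acyl group cis to C1.

**Step 4**
Reactants: **6**
Product: **7** ethyl (4R,5R)‑5‑(dimethoxymethyl)‑4‑(1,3,3‑trimethoxyprop‑1‑en‑2‑yl)‑4‑(triethylsilyloxy)cyclopent‑1‑ene‑1‑carboxylate (E/Z mixture, inconsequential)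
Conditions: MeOCH2PPh3Cl, KHMDS, THF, 0 → 40 °C
Reagents that add atoms: (methoxymethyl)triphenylphosphonium chloride COC[P+](c1ccccc1)(c1ccccc1)c1ccccc1.[Cl-]
Why: Wittig methoxymethylenation of a non‑enolisable, acetal‑activated ketone installs C11 at the aldehyde level; the enol ether plus adjacent acetal is a masked 2‑substituted malondialdehyde.

**Step 5**
Reactants: **7**
Product: **8** [(4R,5R)‑5‑(dimethoxymethyl)‑4‑(1,3,3‑trimethoxyprop‑1‑en‑2‑yl)‑4‑(triethylsilyloxy)cyclopent‑1‑en‑1‑yl]methanol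
Conditions: DIBAL‑H (2.5 equiv), CH2Cl2, −78 °C; Rochelle salt work‑up
Reagents that add atoms: none
Why: 1,2‑Reduction of the enoate to the allylic alcohol (C10–OH); acetals, enol ether and silyl ether are inert to DIBAL.

**Step 6**
Reactants: **8**
Product: **9** 7β,8β‑epoxy alcohol, [2‑(dimethoxymethyl)‑3‑(1,3,3‑trimethoxyprop‑1‑en‑2‑yl)‑3‑(triethylsilyloxy)‑6‑oxabicyclo[3.1.0]hexan‑1‑yl]methanol (epoxide cis to OTES, trans to CH(OMe)2)
Conditions: Ti(OiPr)4 (10 mol %), L‑(+)‑DIPT (12 mol %), TBHP, 4 Å MS, CH2Cl2, −20 °C; basic work‑up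
Reagents that add atoms: tert‑butyl hydroperoxide CC(C)(C)OO
Why: Sharpless asymmetric epoxidation of the allylic alcohol; L‑(+)‑tartrate delivers oxygen to the β face, matching the substrate bias (anti to the adjacent C9 substituent), and the undirected enol ether is untouched.

**Step 7**
Reactants: **9**
Product: **10** triol (7β‑OH, 8α‑OH, 8β‑CH2OH, 5β‑OTES, 9β‑H): 1‑(hydroxymethyl)‑5‑(dimethoxymethyl)‑4‑(1,3,3‑trimethoxyprop‑1‑en‑2‑yl)‑4‑(triethylsilyloxy)cyclopentane‑1,2‑diol
Conditions: 0.5 M NaOH, t‑BuOH/H2O (3:1), 65 °C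
Reagents that add atoms: water/hydroxide, O
Why: Payne rearrangement (C10–O⁻ attacks C8 with inversion, giving the 8α,10‑spiro‑epoxide and 7β‑O⁻) followed by hydroxide opening at primary C10; this fixes 7β‑OH/8α‑OH, while the 5‑O stays silylated so it cannot attack C10.

**Step 8**
Reactants: **10**
Product: **11** 1‑(chloromethyl)‑5‑(dimethoxymethyl)‑4‑(1,3,3‑trimethoxyprop‑1‑en‑2‑yl)‑4‑(triethylsilyloxy)cyclopentane‑1,2‑diol (configuration as **10**)
Conditions: TsCl (1.1 equiv), Et3N, Bu2SnO (cat.), CH2Cl2, 0 °C; then LiCl, DMF, 60 °C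
Reagents that add atoms: LiCl [Li+].[Cl-] (tosyl is transient)
Why: Tin‑catalysed selective sulfonylation of the primary OH, then chloride displacement (directly or via the transient 8,10‑epoxide); either path gives 10‑Cl with C8 unchanged.

**Step 9**
Reactants: **11**
Product: **12** [2‑(chloromethyl)‑2‑hydroxy‑3‑(dimethoxymethyl)‑4‑(1,3,3‑trimethoxyprop‑1‑en‑2‑yl)‑4‑(triethylsilyloxy)cyclopentyl] acetate (7β‑OAc)
Conditions: Ac2O, pyridine, DMAP (cat.), CH2Cl2, 0 °C
Reagents that add atoms: acetic anhydride CC(=O)OC(C)=O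
Why: Selective acetylation of the only secondary hydroxyl; the tertiary 8‑OH does not react under these conditions.

**Step 10**
Reactants: **12**
Product: **13** (1R,4aR,6S,7S,7aS)‑7‑(chloromethyl)‑4‑formyl‑1,4a,7‑trihydroxy‑1,4a,5,6,7,7a‑hexahydrocyclopenta[c]pyran‑6‑yl acetate (cis‑fused lactol, 1β‑OH major)
Conditions: 0.5 M HCl, THF/H2O (4:1), 0 °C → rt
Reagents that add atoms: water, O
Why: Acid unmasks the malondialdehyde unit (via a 1,3‑dialkoxyallyl cation, so C4 stays sp2 and the 5‑OH cannot undergo retro‑aldol or dehydration) and the C1 aldehyde, which close to the thermodynamically favoured enol‑ether lactol (vinylogous formate); TES is cleaved in the same operation.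

**Step 11**
Reactants: **13**
Product: **14** (1S,4aR,6S,7S,7aS)‑6‑acetoxy‑7‑(chloromethyl)‑4‑formyl‑4a,7‑dihydroxy‑1,4a,5,6,7,7a‑hexahydrocyclopenta[c]pyran‑1‑yl 3‑methylbutanoate
Conditions: isovaleryl chloride (1.2 equiv), pyridine, CH2Cl2, −20 → 0 °C
Reagents that add atoms: isovaleryl chloride CC(C)CC(Cl)=O
Why: Anomeric O‑acylation of the lactol (the only acylable OH; the others are tertiary); the favoured β‑lactol (anomeric effect, as in natural 1β‑O‑substituted iridoids) gives the 1β‑ester.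

**Step 12**
Reactants: **14**
Product: **15** (1S,4aR,6S,7S,7aS)‑6‑acetoxy‑7‑(chloromethyl)‑4a,7‑dihydroxy‑4‑(hydroxymethyl)‑1,4a,5,6,7,7a‑hexahydrocyclopenta[c]pyran‑1‑yl 3‑methylbutanoate (used immediately)
Conditions: NaBH4, THF/MeOH (5:1), −30 °C; pH 7 buffer quench
Reagents that add atoms: none
Why: Chemoselective 1,2‑reduction of the vinylogous formyl group; esters, the anomeric acylal and the chlorohydrin survive brief borohydride exposure at low temperature.

## Side‑chain acid

**Step 13**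
Reactants: **16** D‑valine
Product: **17** (R)‑2‑hydroxy‑3‑methylbutanoic acid
Conditions: NaNO2, 1 M H2SO4, 0 °C → rt
Reagents that add atoms: water, O
Why: Diazotisation with net retention (double inversion through the α‑lactone) converts NH2 into OH.

**Step 14**
Reactants: **17**
Product: **18** benzyl (R)‑2‑hydroxy‑3‑methylbutanoate
Conditions: BnBr, Cs2CO3, DMF, rt
Reagents that add atoms: benzyl bromide BrCc1ccccc1 (protecting group)
Why: Carboxylate O‑alkylation protects the acid without touching the stereocentre.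

**Step 15**
Reactants: **18**
Product: **19** benzyl (R)‑3‑methyl‑2‑(3‑methylbutanoyloxy)butanoate
Conditions: isovaleryl chloride, pyridine, DMAP (cat.), CH2Cl2, 0 °C
Reagents that add atoms: isovaleryl chloride CC(C)CC(Cl)=O
Why: Simple O‑acylation of the secondary alcohol.

**Step 16**
Reactants: **19**
Product: **20** (R)‑3‑methyl‑2‑(3‑methylbutanoyloxy)butanoic acid
Conditions: H2 (1 atm), 10% Pd/C, EtOAc, rt
Reagents that add atoms: none
Why: Hydrogenolysis removes the benzyl ester and leaves the alkyl ester intact.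

## Fragment coupling

**Step 17**
Reactants: **15**; **20**
Product: **21** Volvaltrate B
Conditions: DIC, DMAP (0.2 equiv), CH2Cl2, −10 → 0 °C
Reagents that add atoms: none
Why: Steglich esterification of the only primary hydroxyl (the others are tertiary) under near‑neutral conditions that tolerate the enol‑acetal, the chlorohydrin and the α‑acyloxy stereocentre.

## Compound list

1 | 1,1‑dimethoxypropan‑2‑one | CC(=O)C(OC)OC | starting material
2 | 2,2‑dimethoxyacetaldehyde | O=CC(OC)OC | starting material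
3 | (E)‑1,1,5,5‑tetramethoxypent‑3‑en‑2‑one | COC(OC)C(=O)/C=C/C(OC)OC | intermediate
4 | ethyl buta‑2,3‑dienoate | C=C=CC(=O)OCC | starting material
5 | ethyl (4R,5S)‑4‑(2,2‑dimethoxyacetyl)‑5‑(dimethoxymethyl)cyclopent‑1‑ene‑1‑carboxylate | CCOC(=O)C1=CC[C@@H](C(=O)C(OC)OC)[C@@H]1C(OC)OC | intermediate
6 | ethyl (4R,5R)‑4‑(2,2‑dimethoxyacetyl)‑5‑(dimethoxymethyl)‑4‑(triethylsilyloxy)cyclopent‑1‑ene‑1‑carboxylate | CCOC(=O)C1=CC[C@](O[Si](CC)(CC)CC)(C(=O)C(OC)OC)[C@@H]1C(OC)OC | intermediate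
7 | ethyl (4R,5R)‑5‑(dimethoxymethyl)‑4‑(1,3,3‑trimethoxyprop‑1‑en‑2‑yl)‑4‑(triethylsilyloxy)cyclopent‑1‑ene‑1‑carboxylate | CCOC(=O)C1=CC[C@](O[Si](CC)(CC)CC)(C(=COC)C(OC)OC)[C@@H]1C(OC)OC | intermediate
8 | [(4R,5R)‑5‑(dimethoxymethyl)‑4‑(1,3,3‑trimethoxyprop‑1‑en‑2‑yl)‑4‑(triethylsilyloxy)cyclopent‑1‑en‑1‑yl]methanol | OCC1=CC[C@](O[Si](CC)(CC)CC)(C(=COC)C(OC)OC)[C@@H]1C(OC)OC | intermediate
9 | 7β,8β‑epoxy alcohol (6‑oxabicyclo[3.1.0]hexan‑1‑yl)methanol derivative | [C@H]12C[C@](O[Si](CC)(CC)CC)(C(=COC)C(OC)OC)[C@H](C(OC)OC)[C@@]1(CO)O2 | intermediate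
10 | triol (7β‑OH, 8α‑OH, 8β‑CH2OH) | O[C@H]1C[C@](O[Si](CC)(CC)CC)(C(=COC)C(OC)OC)[C@H](C(OC)OC)[C@@]1(O)CO | intermediate
11 | chlorodiol (7β‑OH, 8α‑OH, 8β‑CH2Cl) | O[C@H]1C[C@](O[Si](CC)(CC)CC)(C(=COC)C(OC)OC)[C@H](C(OC)OC)[C@@]1(O)CCl | intermediate
12 | 7β‑acetate of 11 | CC(=O)O[C@H]1C[C@](O[Si](CC)(CC)CC)(C(=COC)C(OC)OC)[C@H](C(OC)OC)[C@@]1(O)CCl | intermediate
13 | (1R,4aR,6S,7S,7aS)‑7‑(chloromethyl)‑4‑formyl‑1,4a,7‑trihydroxy‑hexahydrocyclopenta[c]pyran‑6‑yl acetate | CC(=O)O[C@H]1C[C@]2(O)C(C=O)=CO[C@@H](O)[C@@H]2[C@@]1(O)CCl | intermediate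
14 | 1β‑O‑isovaleryl 4‑formyl core | CC(=O)O[C@H]1C[C@]2(O)C(C=O)=CO[C@@H](OC(=O)CC(C)C)[C@@H]2[C@@]1(O)CCl | intermediate
15 | 1β‑O‑isovaleryl 4‑(hydroxymethyl) core | CC(=O)O[C@H]1C[C@]2(O)C(CO)=CO[C@@H](OC(=O)CC(C)C)[C@@H]2[C@@]1(O)CCl | intermediate
16 | D‑valine | CC(C)[C@@H](N)C(=O)O | starting material
17 | (R)‑2‑hydroxy‑3‑methylbutanoic acid | CC(C)[C@@H](O)C(=O)O | intermediate
18 | benzyl (R)‑2‑hydroxy‑3‑methylbutanoate | CC(C)[C@@H](O)C(=O)OCc1ccccc1 | intermediate
19 | benzyl (R)‑3‑methyl‑2‑(3‑methylbutanoyloxy)butanoate | CC(C)CC(=O)O[C@H](C(C)C)C(=O)OCc1ccccc1 | intermediate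
20 | (R)‑3‑methyl‑2‑(3‑methylbutanoyloxy)butanoic acid | CC(C)CC(=O)O[C@H](C(C)C)C(=O)O | intermediate
21 | Volvaltrate B, [(1S,4aR,6S,7S,7aS)‑6‑acetoxy‑7‑(chloromethyl)‑4a,7‑dihydroxy‑1‑(3‑methylbutanoyloxy)‑1,4a,5,6,7,7a‑hexahydrocyclopenta[c]pyran‑4‑yl]methyl (2R)‑3‑methyl‑2‑(3‑methylbutanoyloxy)butanoate | CC(=O)O[C@H]1C[C@]2(O)C(COC(=O)[C@H](OC(=O)CC(C)C)C(C)C)=CO[C@@H](OC(=O)CC(C)C)[C@@H]2[C@@]1(O)CCl | target

## Step count and risks

Total step count: 17. Longest linear sequence: 13 (steps 1–12, then 17); the four‑step acid branch (13–16) runs in parallel.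

Steps most likely to fail:

- **Step 2 (asymmetric [3+2]).** The bis‑acetal enone is an untested acceptor, so rate, α/γ regioselectivity and ee are uncertain. Fallback: build the ring stepwise by Rh/chiral‑diene conjugate addition of the (Z)‑alkenylboronate from mono‑protected but‑2‑yne‑1,4‑diol to **3**, then intramolecular C5‑enolate allylic alkylation; this rejoins the route at the stage of **8**.
- **Step 4 (Wittig on a hindered ketone next to an enoate).** Addition may be slow, and the ylide may attack or deconjugate the enoate. Fallback: add dimethylsulfonium methylide to form the C4 spiro‑epoxide, then Lewis‑acid Meinwald rearrangement to the C11 aldehyde, which enters step 10 at the same oxidation level.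
- **Step 7 (Payne rearrangement–hydrolysis).** Risks are competing direct epoxide opening and loss of TES, which would let the 5‑alkoxide attack C10. Fallback: make the N‑phenylcarbamate of **9** and use BF3‑promoted intramolecular opening at C8 to a cyclic carbonate (same inversion at C8, no strong base), then hydrolyse to **10**.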